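If the passing of starting material into tight pair were the rate-limiting step, percent target at a given time would not depend on the charge, and the flask would repeat the amber reading of 12.0% at 90.0 min, the asked end time. That symmetric case is the zero of the scale. If capture by the coupling partner set the pace instead, percent per minute would follow the partner's concentration, which in the flask stands at twice the amber one. The amber reading times that ratio is the proportional yield, Y = 24.0%.

| flask | starting material | coupling partner | remark | time |
|---|---|---|---|---|
| amber | 0.75 M | 1.2 equiv | run made earlier |  |
| flask | 1.5 M | 1.20 equiv |  | 1.5 h |

amber run (percent of the starting material charged): time / min: target / % = 25.0: 3.7; 50.0: 7.2; 60.0: 9.6; 90.0: 12.0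

(each reading ± 0.5 percentage points)

- steps thought possible: starting material <-> tight pair; tight pair <-> loose pair; coupling partner + tight pair -> target; coupling partner + loose pair -> isomer of the product A; target <-> isomer of the product B

- amount of target in percent of the starting material charged, at 10 min, 30 min and 1.5 h

The span between these two amounts, 12 percentage points, is large against the scatter of 0.5 points. One concentration gives no position on it, so the reckoning here takes the middle for the flask at 1.5 h: 18.0%.

The forecast gives 2.6%, 7.5% and 20%, on the ground that “If ionization is partly limiting, the rate rises by less than double”. Its last value stands above that middle and below Y.

The flask gives 4.31% at 10 min, 9.88% at 30 min and 18.8% at 1.5 h.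

starting material ⇌ tight pair (K = 2.10 × 10⁻⁴, k = 0.0270 /min); tight pair ⇌ loose pair (K = 1.10, k = 1.60 /min); coupling partner + tight pair → target (k = 17.0 /M/min); coupling partner + loose pair → isomer of the product A (k = 34.0 /M/min); target ⇌ isomer of the product B (K = 1.00, k = 0.0290 /min) By that step taken alone, both ways together, target and isomer of the product B relax with a half-life of 0.199 h, short against 1.5 h, and at 1.50 h the flask holds 13.8% of that isomer. The flask's target lies 56.7% of the way from the amber reading to Y, and 5.2 points below Y.

(The data are calculated with constants of no real substance; scatter was added.)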